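**Retrosynthetic overview**
1. The target is acyclic apart from the purchased phenyl ring and has no stereocentre, so no ring is formed at any stage and only two bonds are disconnected.
2. Last disconnection: the C3–C4 bond of the acyl chain (C22 + C3), made by a new copper-catalysed 1,4-addition of an alkylborane to an acrylate ester.
3. The ester C–O bond is set first, inside the C3 unit: 2-phenylethanol (1) + acrylic acid (2) give 2-phenylethyl acrylate (3).
4. The C22 unit: 1-bromooctadecane (4) + but-3-enylmagnesium bromide (5) give docos-1-ene (6); its hydroboration product 9-docosyl-9-BBN (7) adds to 3 to give the target (8).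

Assumption: the target has no stereocentre and no stereogenic double bond, so "the single enantiomer given" is read as the achiral compound exactly as drawn.

**Route**

Step 1
Reactants: 1 2-phenylethanol, 2 acrylic acid
Product: 3 2-phenylethyl acrylate
Conditions: 2 (1.3 equiv), p-TsOH·H2O (2 mol %), 4-methoxyphenol (0.2 mol %), air bleed, toluene, reflux, Dean–Stark; aq NaHCO3 wash; vacuum distillation
Reagents that add atoms: none
Why: Fischer esterification driven to completion by azeotropic removal of water, with 4-methoxyphenol suppressing radical polymerisation of the acrylate; no stereocentre is formed.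

Step 2
Reactants: 4 1-bromooctadecane, 5 but-3-enylmagnesium bromide
Product: 6 docos-1-ene
Conditions: 5 (1.3 equiv, 0.5 M in THF, slow addition), Li2CuCl4 (3 mol %), NMP (4 equiv), THF, 0 °C to rt; bulb-to-bulb distillation, then crystallisation from acetone
Reagents that add atoms: none
Why: Kochi-type copper-catalysed sp3–sp3 cross-coupling of a primary alkyl bromide with a primary alkyl Grignard reagent, in which NMP suppresses β-hydride elimination and homocoupling and the remote terminal alkene of 5 is inert; no stereocentre is formed.

Step 3
Reactants: 6 docos-1-ene, 3 2-phenylethyl acrylate
Product: 8 2-phenylethyl pentacosanoate, via 9-docosyl-9-BBN 7 (not isolated)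
Conditions: 6 (1.3 equiv), (9-BBN-H)2 (0.62 equiv), THF, 60 °C, 2 h; then CuCl (5 mol %), IMes·HCl (1,3-dimesitylimidazolium chloride, 6 mol %), KOt-Bu (12 mol %), BHT (2 mol %), 3 (1.0 equiv) and t-BuOH (1.5 equiv) co-added over 2 h, THF–1,4-dioxane, 40 °C, rigorously degassed; aq NH4Cl
Reagents that add atoms: none
Why: Proposed new method: anti-Markovnikov hydroboration of 6 with 9-BBN-H places boron on C1, the (IMes)Cu–Ot-Bu formed in situ takes the primary docosyl group from boron onto monovalent copper through a Cu–O–B bridged borate (the bicyclic B–C bonds do not transfer), the docosylcopper inserts the unhindered acrylate 3 in the 1,4-sense to give a copper enolate, and t-BuOH protonates that enolate before it can add to a second acrylate and so regenerates Cu–Ot-Bu, which keeps the alkoxide catalytic and forms the C3–C4 bond without creating a stereocentre; the closest known reaction type is the copper-catalysed conjugate addition of alkyl-9-BBN reagents to activated β-substituted acceptors (aryl enoates, acyl imidazoles), combined with the alcohol-driven turnover of copper enolates known from CuH 1,4-reductions, whereas a simple β-unsubstituted alkyl acrylate, which normally polymerises in the presence of alkylboranes, has not been used as the acceptor.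

**Compound list**
1 | 2-phenylethanol | OCCc1ccccc1 | starting material
2 | acrylic acid | C=CC(=O)O | starting material
3 | 2-phenylethyl acrylate | C=CC(=O)OCCc1ccccc1 | intermediate
4 | 1-bromooctadecane | CCCCCCCCCCCCCCCCCCBr | starting material
5 | but-3-enylmagnesium bromide | C=CCC[Mg]Br | starting material
6 | docos-1-ene | CCCCCCCCCCCCCCCCCCCCC=C | intermediate
7 | 9-docosyl-9-borabicyclo[3.3.1]nonane (9-docosyl-9-BBN) | CCCCCCCCCCCCCCCCCCCCCCB1C2CCCC1CCC2 | intermediate
8 | 2-phenylethyl pentacosanoate (achiral) | CCCCCCCCCCCCCCCCCCCCCCCCC(=O)OCCc1ccccc1 | target

**Step count and risks**

Total step count: 3. Longest linear sequence: 2 steps (4 → 6 → 8, or 1 → 3 → 8).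

The three steps most likely to fail, most risky first:

Step 3 (the proposed new step). The copper enolate may add to further acrylate and give oligomers. The docosylcopper may be protonated by t-BuOH to docosane before it meets the acrylate. Boron-to-copper transfer may be too slow with only catalytic alkoxide. The fallback uses known chemistry only; it sets out from 6 and comes back to the route at 8. Peroxide-initiated anti-Markovnikov addition of HBr to 6 (HBr gas, dibenzoyl peroxide, hexane, 0 °C) gives 1-bromodocosane F1. A classical Giese radical addition of 1-bromodocosane F1 to acrylate 3 (3 equiv), with (Me3Si)3SiH added slowly and AIBN in toluene at 80 °C, then gives 8 directly.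

Step 2. Homocoupling (hexatriacontane), reduction (octadecane) and β-hydride elimination (octadec-1-ene) give hydrocarbons that are hard to separate from 6. Octadec-1-ene is the dangerous one, because it would be carried through step 3 to a C21 homologue of the target. The fallback replaces the catalytic cross-coupling by a sulfone-carbanion alkylation with polar, crystallisable intermediates; it sets out from 4 and comes back to the route at 6. Compound 4 with PhSO2Na (DMF, 80 °C) gives octadecyl phenyl sulfone F2. Deprotonation with n-BuLi (THF, DMPU, −78 °C) and alkylation with 4-bromobut-1-ene gives racemic 5-(phenylsulfonyl)docos-1-ene F3, which is purified by crystallisation. Reductive desulfonylation with sodium amalgam (Na/Hg, Na2HPO4, MeOH–THF, 0 °C) removes the sulfone, and with it the temporary stereocentre, to give 6.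

Step 1. The acrylate may polymerise during the hot acid-catalysed esterification or the distillation, and 1 may add to the acrylate double bond (oxa-Michael addition). The fallback carries the double bond in masked form; it sets out from 1 and comes back to the route at 3. Acylation of 1 with 3-chloropropanoyl chloride (toluene, 60 °C, no base) gives 2-phenylethyl 3-chloropropanoate F4. Treatment with Et3N (CH2Cl2, 0 °C to rt) eliminates HCl and gives 3 under mild, non-acidic conditions.

**Further compounds**
F1 | step 3 | 1-bromodocosane | CCCCCCCCCCCCCCCCCCCCCCBr
F2 | step 2 | octadecyl phenyl sulfone | CCCCCCCCCCCCCCCCCCS(=O)(=O)c1ccccc1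
F3 | step 2 | 5-(phenylsulfonyl)docos-1-ene (racemic) | C=CCCC(CCCCCCCCCCCCCCCCC)S(=O)(=O)c1ccccc1
F4 | step 1 | 2-phenylethyl 3-chloropropanoate | ClCCC(=O)OCCc1ccccc1
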